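**Retrosynthetic overview**
- Feature: in ring C, C2 is a CH2 bonded only to O1 and C3. C3, the one stereocentre, lies between the C4 ketone and ring B. C2 is therefore treated as the methyl carbon of an ortho-methoxy group on ring A, and C3 as a donor-acceptor carbene carbon.
- Last skeletal bond: C2–C3, made by enantioselective dirhodium-catalysed C–H insertion of an alpha-aryl-alpha-diazoketone. Rings A and B are bought; ring C is the only ring built and it closes last, followed only by fluoride desilylation.
- The diazoketone comes from a deoxybenzoin by diazo transfer. The deoxybenzoin (C3–C4 bond) comes from a ring B benzylzinc chloride and a ring A aroyl chloride under palladium catalysis.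
- Ring B comes from 2,3,4-trihydroxybenzaldehyde by O4-prenylation, aromatic Claisen shift to C5 and O4-methylation. O2 and O3 travel as MOM ethers while O4 is a free phenol, because a silylene would migrate onto it. They are changed to the di-tert-butylsilylene once O4 is capped.

Key step: step 13

Assumption: one enantiomer of the tert-leucinate ligand set is taken to expose the carbene face that leads to (3S). Both antipodes of tert-leucine are sold, so whichever Rh2(PTTL)4 antipode proves to deliver the drawn product is used.

**Step 1**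
Reactants: 1 2,3,4-trihydroxybenzaldehyde; 2 prenyl bromide (1-bromo-3-methylbut-2-ene)
Product: 3 2,3-dihydroxy-4-(3-methylbut-2-enyloxy)benzaldehyde
Conditions: NaHCO3, DMF, 40 °C, Ar
Reagents that add atoms: none
Why: Williamson ether synthesis; the 4-OH, para to the formyl group, is the most acidic phenol and the one ionised by hydrogencarbonate, while the 2-OH is held in a hydrogen bond to the aldehyde, so one equivalent of the allylic bromide should alkylate O4.

**Step 2**
Reactants: 3 2,3-dihydroxy-4-(3-methylbut-2-enyloxy)benzaldehyde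
Product: 4 2,3-bis(methoxymethoxy)-4-(3-methylbut-2-enyloxy)benzaldehyde
Conditions: NaH, MOMCl, DMF, 0 °C
Reagents that add atoms: chloromethyl methyl ether, COCCl
Why: MOM protection (O-alkylation of both phenoxides); MOM ethers cannot migrate to the phenol that step 3 unveils, tolerate hot amine solvent and carbonate base, and leave in dilute acid.

**Step 3**
Reactants: 4 2,3-bis(methoxymethoxy)-4-(3-methylbut-2-enyloxy)benzaldehyde
Product: 5 4-hydroxy-2,3-bis(methoxymethoxy)-5-(2-methylbut-3-en-2-yl)benzaldehyde
Conditions: PhNEt2, 195 °C, sealed tube, Ar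
Reagents that add atoms: none
Why: Aromatic Claisen rearrangement; the [3,3] shift inverts the prenyl unit to the 1,1-dimethylallyl group at C5, the only ortho position whose dienone can tautomerise (the shift to C3 is reversible), and the amine solvent suppresses acid-catalysed ring closure of the new phenol onto the alkene.

**Step 4**
Reactants: 5 4-hydroxy-2,3-bis(methoxymethoxy)-5-(2-methylbut-3-en-2-yl)benzaldehyde
Product: 6 4-methoxy-2,3-bis(methoxymethoxy)-5-(2-methylbut-3-en-2-yl)benzaldehyde
Conditions: MeI, K2CO3, DMF, rt
Reagents that add atoms: iodomethane, CI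
Why: Williamson methylation of the single free phenol, whose acidity (para-formyl) offsets its crowding; capping O4 also ends any chance of abnormal Claisen isomerisation or dihydrobenzofuran formation.

**Step 5**
Reactants: 6 4-methoxy-2,3-bis(methoxymethoxy)-5-(2-methylbut-3-en-2-yl)benzaldehyde
Product: 7 2,3-dihydroxy-4-methoxy-5-(2-methylbut-3-en-2-yl)benzaldehyde
Conditions: 3 M aq HCl, THF, 45 °C
Reagents that add atoms: none
Why: Acid hydrolysis of the two aryl MOM acetals; the monosubstituted alkene is not protonated by dilute acid and, with O4 methylated, has no neighbouring phenol to cyclise onto.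

**Step 6**
Reactants: 7 2,3-dihydroxy-4-methoxy-5-(2-methylbut-3-en-2-yl)benzaldehyde
Product: 8 2,2-di-tert-butyl-7-methoxy-6-(2-methylbut-3-en-2-yl)-1,3,2-benzodioxasilole-4-carbaldehyde
Conditions: tBu2Si(OTf)2, 2,6-lutidine, CH2Cl2, 0 °C
Reagents that add atoms: di-tert-butylsilyl bis(trifluoromethanesulfonate), CC(C)(C)[Si](OS(=O)(=O)C(F)(F)F)(OS(=O)(=O)C(F)(F)F)C(C)(C)C
Why: Cyclic silylene formation on the catechol with the very electrophilic bis(triflate), which also silylates the hydrogen-bonded 2-OH; no free phenol remains to which the silylene could migrate.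

**Step 7**
Reactants: 8 silylene aldehyde
Product: 9 [2,2-di-tert-butyl-7-methoxy-6-(2-methylbut-3-en-2-yl)-1,3,2-benzodioxasilol-4-yl]methanol
Conditions: iBu2AlH, CH2Cl2, −78 °C; aq potassium sodium tartrate
Reagents that add atoms: none
Why: Hydride reduction of the aldehyde; the weakly nucleophilic aluminium alkoxide at low temperature and the near-neutral work-up should prevent O-to-O silyl migration from O2 to the benzylic oxygen, and the vinyl group is not hydroaluminated at −78 °C.

**Step 8**
Reactants: 9 benzylic alcohol
Product: 10 4-(chloromethyl)-2,2-di-tert-butyl-7-methoxy-6-(2-methylbut-3-en-2-yl)-1,3,2-benzodioxasilole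
Conditions: PPh3, NCS (premixed), THF, −20 to 0 °C; pentane trituration, filtration, used at once
Reagents that add atoms: N-chlorosuccinimide, O=C1CCC(=O)N1Cl
Why: Appel-type chlorination through an alkoxyphosphonium salt under neutral conditions, fast for this electron-rich benzylic alcohol and free of HCl that could open the silylene.

**Step 9**
Reactants: 11 4-hydroxy-2-methoxybenzoic acid
Product: 12 tert-butyldimethylsilyl 4-(tert-butyldimethylsilyloxy)-2-methoxybenzoate
Conditions: TBSCl (2.3 equiv), imidazole, DMF, rt
Reagents that add atoms: tert-butyldimethylsilyl chloride, CC(C)(C)[Si](C)(C)Cl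
Why: Imidazole-promoted silylation of phenol and carboxylic acid in one operation, giving the silyl ester needed for neutral acid chloride formation.

**Step 10**
Reactants: 12 bis-silylated acid
Product: 13 4-(tert-butyldimethylsilyloxy)-2-methoxybenzoyl chloride
Conditions: (COCl)2, DMF (cat.), CH2Cl2, 0 °C to rt; evaporation
Reagents that add atoms: oxalyl chloride, O=C(Cl)C(=O)Cl
Why: Vilsmeier-type conversion of a silyl ester into the acid chloride, which releases a chlorosilane instead of HCl, so the aryl silyl ether should stay in place.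

**Step 11**
Reactants: 10 benzylic chloride; 13 aroyl chloride
Product: 15 deoxybenzoin 1-[4-(tert-butyldimethylsilyloxy)-2-methoxyphenyl]-2-[2,2-di-tert-butyl-7-methoxy-6-(2-methylbut-3-en-2-yl)-1,3,2-benzodioxasilol-4-yl]ethan-1-one, via benzylzinc chloride 14 (not isolated)
Conditions: Zn dust, LiCl, THF, 0 to 25 °C, decanted from excess Zn; then 13, Pd(PPh3)4 (5 mol %), THF, 25 °C
Reagents that add atoms: zinc, [Zn] (held only in 14)
Why: LiCl-promoted zinc insertion into a benzylic chloride, then Negishi acylation with zerovalent palladium; this gives the ketone directly without an alkoxide intermediate that could attack silicon, and the mild organozinc leaves silyl ethers, vinyl group and the acidic product untouched.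

**Step 12**
Reactants: 15 deoxybenzoin
Product: 16 2-diazo-1-[4-(tert-butyldimethylsilyloxy)-2-methoxyphenyl]-2-[2,2-di-tert-butyl-7-methoxy-6-(2-methylbut-3-en-2-yl)-1,3,2-benzodioxasilol-4-yl]ethan-1-one
Conditions: p-ABSA, DBU, dry MeCN, 0 °C to rt, dark
Reagents that add atoms: 4-acetamidobenzenesulfonyl azide, CC(=O)Nc1ccc(cc1)S(=O)(=O)N=[N+]=[N-]
Why: Regitz diazo transfer; the methylene group is activated by both the aroyl group and ring B, which is the standard situation for direct transfer to benzyl aryl ketones, and exclusion of water protects the aryl silyl ethers from DBU.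

**Step 13**
Reactants: 16 alpha-aryl-alpha-diazoketone
Product: 17 (3S)-7-(tert-butyldimethylsilyloxy)-3-[2,2-di-tert-butyl-7-methoxy-6-(2-methylbut-3-en-2-yl)-1,3,2-benzodioxasilol-4-yl]-2,3-dihydro-4H-chromen-4-one
Conditions: Rh2(PTTL)4 (2 mol %, enantiomer giving the 3S ketone), 4 Å MS, toluene, −20 °C to rt, slow addition of 16 by syringe pump, final 0.01 M
Reagents that add atoms: none
Why: Proposed new method: the divalent rhodium dimer expels N2 from 16 to give a metal-bound carbene at C3 (ring B as donor, the aroyl group as acceptor), which engages a C–H bond of the ring A methoxy group in a concerted, asynchronous three-centre transition state in which hydrogen moves to C3 with hydridic character while the oxygen lone pair stabilises the developing positive charge on the methyl carbon, so that C2–C3 and C3–H form on the same carbene face. The closest known reaction types are the dirhodium carboxylate-catalysed insertion of 2-alkoxyphenyl alpha-diazoketones into O–CH2R bonds to give chroman-4-ones and the insertion of aryldiazoacetates into aryl methyl ethers to give dihydrobenzofurans; the new element is the pairing of an alpha-aryl diazoketone with a primary O–CH3 bond. Ring C closes as a six-membered ring by 1,6-insertion along the preformed chain C3–C4–C4a–C8a–O1–C2, the normally favoured 1,5-site being O1, which carries no hydrogen. C3, the only stereocentre, is fixed by the chiral pocket of the four N-phthaloyl-tert-leucinate ligands, which should leave one carbene face open to the tethered methyl group, and neither acid nor base is present to enolise the product. The step needs insertion to outrun attack of the methoxy oxygen (oxonium ylide, then 1,2-methyl shift to a benzofuranone), Wolff rearrangement, insertion on the ring B side and bimolecular cyclopropanation or dimerisation: ylide formation is reversible and methyl migrates poorly, the aryl donor tempers the carbene, the tied-back silylene leaves no C–H next to O2' and only remote unactivated tert-butyl C–H bonds, the vinyl group is shielded by its quaternary neighbour, and slow addition at high dilution disfavours all bimolecular paths.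

**Step 14**
Reactants: 17 protected (3S)-isoflavanone
Product: 18 (3S)-7-hydroxy-3-[2,3-dihydroxy-4-methoxy-5-(2-methylbut-3-en-2-yl)phenyl]-2,3-dihydro-4H-chromen-4-one (CNP0134633.1)
Conditions: Et3N·3HF (excess), THF, 0 °C to rt, Ar; pH 6 buffer work-up
Reagents that add atoms: none
Why: Fluoride-mediated cleavage of the aryl silyl ether and the catechol silylene in a mildly acidic medium, which should avoid both base-induced enolisation at C3 and acid-driven dehydration of the 2'-hydroxy ketone.

**Compound list**
1 | 2,3,4-trihydroxybenzaldehyde | O=Cc1ccc(O)c(O)c1O | starting material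
2 | prenyl bromide (1-bromo-3-methylbut-2-ene) | CC(C)=CCBr | starting material
3 | 2,3-dihydroxy-4-(3-methylbut-2-enyloxy)benzaldehyde | O=Cc1ccc(OCC=C(C)C)c(O)c1O | intermediate
4 | 2,3-bis(methoxymethoxy)-4-(3-methylbut-2-enyloxy)benzaldehyde | O=Cc1ccc(OCC=C(C)C)c(OCOC)c1OCOC | intermediate
5 | 4-hydroxy-2,3-bis(methoxymethoxy)-5-(2-methylbut-3-en-2-yl)benzaldehyde | O=Cc1cc(C(C)(C)C=C)c(O)c(OCOC)c1OCOC | intermediate
6 | 4-methoxy-2,3-bis(methoxymethoxy)-5-(2-methylbut-3-en-2-yl)benzaldehyde | O=Cc1cc(C(C)(C)C=C)c(OC)c(OCOC)c1OCOC | intermediate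
7 | 2,3-dihydroxy-4-methoxy-5-(2-methylbut-3-en-2-yl)benzaldehyde | O=Cc1cc(C(C)(C)C=C)c(OC)c(O)c1O | intermediate
8 | 2,2-di-tert-butyl-7-methoxy-6-(2-methylbut-3-en-2-yl)-1,3,2-benzodioxasilole-4-carbaldehyde | O=Cc1cc(C(C)(C)C=C)c(OC)c2O[Si](C(C)(C)C)(C(C)(C)C)Oc12 | intermediate
9 | [2,2-di-tert-butyl-7-methoxy-6-(2-methylbut-3-en-2-yl)-1,3,2-benzodioxasilol-4-yl]methanol | OCc1cc(C(C)(C)C=C)c(OC)c2O[Si](C(C)(C)C)(C(C)(C)C)Oc12 | intermediate
10 | 4-(chloromethyl)-2,2-di-tert-butyl-7-methoxy-6-(2-methylbut-3-en-2-yl)-1,3,2-benzodioxasilole | ClCc1cc(C(C)(C)C=C)c(OC)c2O[Si](C(C)(C)C)(C(C)(C)C)Oc12 | intermediate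
11 | 4-hydroxy-2-methoxybenzoic acid | COc1cc(O)ccc1C(=O)O | starting material
12 | tert-butyldimethylsilyl 4-(tert-butyldimethylsilyloxy)-2-methoxybenzoate | COc1cc(O[Si](C)(C)C(C)(C)C)ccc1C(=O)O[Si](C)(C)C(C)(C)C | intermediate
13 | 4-(tert-butyldimethylsilyloxy)-2-methoxybenzoyl chloride | COc1cc(O[Si](C)(C)C(C)(C)C)ccc1C(=O)Cl | intermediate
14 | {[2,2-di-tert-butyl-7-methoxy-6-(2-methylbut-3-en-2-yl)-1,3,2-benzodioxasilol-4-yl]methyl}zinc chloride (in solution with LiCl, not isolated) | Cl[Zn]Cc1cc(C(C)(C)C=C)c(OC)c2O[Si](C(C)(C)C)(C(C)(C)C)Oc12 | intermediate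
15 | deoxybenzoin with 2-methoxy-4-TBSO ring A and silylene-protected ring B | COc1cc(O[Si](C)(C)C(C)(C)C)ccc1C(=O)Cc1cc(C(C)(C)C=C)c(OC)c2O[Si](C(C)(C)C)(C(C)(C)C)Oc12 | intermediate
16 | alpha-diazo deoxybenzoin (key-step precursor) | COc1cc(O[Si](C)(C)C(C)(C)C)ccc1C(=O)C(=[N+]=[N-])c1cc(C(C)(C)C=C)c(OC)c2O[Si](C(C)(C)C)(C(C)(C)C)Oc12 | intermediate
17 | (3S)-isoflavanone, 7-O-TBS, 2',3'-O-di-tert-butylsilylene (key-step product) | C=CC(C)(C)c1cc([C@H]2COc3cc(O[Si](C)(C)C(C)(C)C)ccc3C2=O)c2O[Si](C(C)(C)C)(C(C)(C)C)Oc2c1OC | intermediate
18 | (3S)-7,2',3'-trihydroxy-4'-methoxy-5'-(1,1-dimethylallyl)isoflavanone, CNP0134633.1 | C=CC(C)(C)c1cc([C@H]2COc3cc(O)ccc3C2=O)c(O)c(O)c1OC | target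

**Totals**
- Total step count: 14.
- Longest linear sequence: 12 (steps 1–8, then 11–14).

**Steps most likely to fail**

1. **Step 13 (key step).** The carbene may be lost to oxonium ylide formation with methyl migration, Wolff rearrangement, dimerisation or intermolecular cyclopropanation. It may also insert with poor facial selectivity. The fallback uses known chemistry, sets out from 15 and returns at 17.
   - BCl3 (CH2Cl2, −78 °C) cleaves, through chelation to the ketone, only the methyl ether ortho to the carbonyl. This gives the 2-hydroxy deoxybenzoin F1.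
   - N,N-dimethylformamide dimethyl acetal (toluene, 80 °C) supplies C2 and closes the isoflavone F2.
   - Asymmetric transfer hydrogenation with RuCl[(S,S)-TsDPEN](p-cymene) in HCO2H/Et3N reduces the enone C=C bond. It then reduces the ketone, with dynamic kinetic resolution of the readily racemising isoflavanone, to the cis-(3S,4S)-isoflavan-4-ol F3.
   - Dess–Martin periodinane (CH2Cl2, 0 °C, no base) re-oxidises C4 and delivers 17.

2. **Step 3 (Claisen).** Possible failures are thermal loss of the prenyl group, onward abnormal-Claisen isomerisation of the new side chain, and ring closure of the liberated phenol onto the alkene. The fallback replaces the sigmatropic shift by a cross-coupling, sets out from 1 and returns at 6.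
   - Borate-masked methylation (Na2B4O7, Me2SO4, aq NaOH) gives 2,3-dihydroxy-4-methoxybenzaldehyde F4.
   - Bromination (Br2, NaOAc, AcOH) should go to C5, which is para to the 2-OH, ortho to the methoxy group and meta to the aldehyde. This gives the 5-bromo aldehyde F5.
   - NaH/MOMCl gives the bis-MOM bromide F6.
   - A branched-selective Suzuki–Miyaura coupling of F6 with prenylboronic acid pinacol ester (Pd(OAc)2, bulky biaryl dialkylphosphine, aq K3PO4, THF) joins the tertiary allyl terminus to C5 and gives 6.

3. **Step 12 (diazo transfer).** Deprotonation of the crowded, electron-rich benzylic position may be slow. The aryl silyl groups may be lost or may migrate during long exposure to DBU. The fallback adds a removable activating group, sets out from 15 and returns at 16.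
   - Enolisation with LiN(SiMe3)2 (THF, −78 °C) and acylation with 2,2,2-trifluoroethyl trifluoroacetate gives the alpha-trifluoroacetyl ketone F7.
   - F7 undergoes detrifluoroacetylative diazo transfer with methanesulfonyl azide, Et3N and one equivalent of water in MeCN at rt. The only base present is then a tertiary amine.

**Further compounds**
F1 | step 13 | 1-[4-(tert-butyldimethylsilyloxy)-2-hydroxyphenyl]-2-[2,2-di-tert-butyl-7-methoxy-6-(2-methylbut-3-en-2-yl)-1,3,2-benzodioxasilol-4-yl]ethan-1-one | Oc1cc(O[Si](C)(C)C(C)(C)C)ccc1C(=O)Cc1cc(C(C)(C)C=C)c(OC)c2O[Si](C(C)(C)C)(C(C)(C)C)Oc12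
F2 | step 13 | isoflavone, 7-O-TBS, 2',3'-O-di-tert-butylsilylene | C=CC(C)(C)c1cc(C2=COc3cc(O[Si](C)(C)C(C)(C)C)ccc3C2=O)c2O[Si](C(C)(C)C)(C(C)(C)C)Oc2c1OC
F3 | step 13 | cis-(3S,4S)-isoflavan-4-ol, 7-O-TBS, 2',3'-O-di-tert-butylsilylene | C=CC(C)(C)c1cc([C@H]2COc3cc(O[Si](C)(C)C(C)(C)C)ccc3[C@H]2O)c2O[Si](C(C)(C)C)(C(C)(C)C)Oc2c1OC
F4 | step 3 | 2,3-dihydroxy-4-methoxybenzaldehyde | COc1ccc(C=O)c(O)c1O
F5 | step 3 | 5-bromo-2,3-dihydroxy-4-methoxybenzaldehyde | COc1c(Br)cc(C=O)c(O)c1O
F6 | step 3 | 5-bromo-4-methoxy-2,3-bis(methoxymethoxy)benzaldehyde | COc1c(Br)cc(C=O)c(OCOC)c1OCOC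
F7 | step 12 | alpha-trifluoroacetyl deoxybenzoin (racemic, largely enolised) | COc1cc(O[Si](C)(C)C(C)(C)C)ccc1C(=O)C(C(=O)C(F)(F)F)c1cc(C(C)(C)C=C)c(OC)c2O[Si](C(C)(C)C)(C(C)(C)C)Oc12
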